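Both prenyl groups of the target sit next to a phenolic oxygen: C6 of ring A beside O5 and C5' of ring B beside O4'. The route therefore rests on cutting the C6–CH2 and C5'–CH2 bonds back to two aryl 1,1-dimethylallyl ethers. One heating of the (2S)-flavanone that carries these ethers on O5 and O4' and methoxymethyl groups on O7 and O2' should move both allyl units to carbon and free both phenols. Both tertiary ethers are put on as propargyl ethers before the fragments are joined, so that no base meets the finished stereocentre. C2 is secured by kinetic resolution directly before the key step.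

Key step: step 9

Remark: flavanone numbering is used (O1, C2, C3, C4, C4a, C5–C8, C8a; ring B C1'–C6'), 2 is taken as a commercial reagent, and C2 is deliberately formed racemic and then resolved, so that every base-mediated or heated operation before the key step is finished before the configuration is fixed.

Step 1
Reactants: 1 2,4-dihydroxybenzaldehyde; 2 3-chloro-3-methylbut-1-yne
Product: 3 2-hydroxy-4-(2-methylbut-3-yn-2-yloxy)benzaldehyde
Conditions: CuCl2·2H2O (1 mol%), DBU (1.3 equiv), MeCN, 0 °C
Reagents that add atoms: none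
Why: Copper-catalysed propargylic substitution (phenoxide attack on a copper-bound tertiary propargyl cation) is the standard way to aryl 1,1-dimethylpropargyl ethers, and only the free, more acidic 4-OH reacts because the 2-OH is tied up in a hydrogen bond to the aldehyde.

Step 2
Reactants: 3 2-hydroxy-4-(2-methylbut-3-yn-2-yloxy)benzaldehyde
Product: 4 2-(methoxymethoxy)-4-(2-methylbut-3-yn-2-yloxy)benzaldehyde
Conditions: MOMCl (1.5 equiv), i-Pr2NEt (2 equiv), CH2Cl2, 0 °C to rt
Reagents that add atoms: chloromethyl methyl ether (MOMCl), COCCl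
Why: Williamson-type O-alkylation caps the remaining phenol with a group that withstands hydroxide, hydrogenation and heat and that later, as an ether-type donor on O2', helps to steer the shift on ring B.

Step 3
Reactants: 5 2,4,6-trihydroxyacetophenone
Product: 6 1-[2,6-dihydroxy-4-(methoxymethoxy)phenyl]ethan-1-one
Conditions: MOMCl (1.0 equiv), i-Pr2NEt (1.1 equiv), THF, 0 °C
Reagents that add atoms: chloromethyl methyl ether (MOMCl), COCCl
Why: Williamson-type O-alkylation with one equivalent of MOMCl should go to the 4-OH, the most acidic hydroxyl and the only one neither chelated nor crowded by the acetyl group, and any over-protected material is easily removed at this cheap stage.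

Step 4
Reactants: 6 1-[2,6-dihydroxy-4-(methoxymethoxy)phenyl]ethan-1-one; 2 3-chloro-3-methylbut-1-yne
Product: 7 1-[2-hydroxy-4-(methoxymethoxy)-6-(2-methylbut-3-yn-2-yloxy)phenyl]ethan-1-one
Conditions: CuCl2·2H2O (2 mol%), DBU (1.3 equiv), 2 (1.1 equiv), MeCN, 0 °C to rt
Reagents that add atoms: none
Why: The same copper-catalysed propargylic substitution etherifies one of the two equivalent ortho hydroxyls, after which the remaining one is firmly chelated to the ketone and hindered, which should stop the reaction at the mono-ether and keeps DBU away from the later stereocentre.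

Step 5
Reactants: 7 1-[2-hydroxy-4-(methoxymethoxy)-6-(2-methylbut-3-yn-2-yloxy)phenyl]ethan-1-one; 4 2-(methoxymethoxy)-4-(2-methylbut-3-yn-2-yloxy)benzaldehyde
Product: 8 (E)-1-[2-hydroxy-4-(methoxymethoxy)-6-(2-methylbut-3-yn-2-yloxy)phenyl]-3-[2-(methoxymethoxy)-4-(2-methylbut-3-yn-2-yloxy)phenyl]prop-2-en-1-one
Conditions: KOH (excess), EtOH/H2O, rt; aq. NH4Cl work-up
Reagents that add atoms: none
Why: Claisen–Schmidt condensation (crossed aldol addition, then E1cB loss of water) of the methyl ketone with the non-enolisable aldehyde gives the (E)-enone, and MOM ethers, tertiary propargyl ethers and terminal alkynes are inert to hydroxide at room temperature.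

Step 6
Reactants: 8 the (E)-chalcone of step 5
Product: 9 rac-7-(methoxymethoxy)-2-[2-(methoxymethoxy)-4-(2-methylbut-3-yn-2-yloxy)phenyl]-5-(2-methylbut-3-yn-2-yloxy)chroman-4-one
Conditions: NaOAc (5 equiv), EtOH, reflux
Reagents that add atoms: none
Why: Acetate-mediated intramolecular oxa-Michael addition (6-endo-trig) of the only free phenol closes ring C, the equilibrium being pushed to the flavanone by the second ortho alkoxy group that twists the chalcone carbonyl out of conjugation; C2 arises here as a racemate on purpose, and the propargyl ethers tolerate 78 °C, which the allyl ethers might not.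

Step 7
Reactants: 9 racemic bis(propargyl ether) flavanone
Product: 10 rac-7-(methoxymethoxy)-2-[2-(methoxymethoxy)-4-(2-methylbut-3-en-2-yloxy)phenyl]-5-(2-methylbut-3-en-2-yloxy)chroman-4-one
Conditions: H2 (1 atm), Pd/CaCO3 poisoned with Pb(OAc)2 (Lindlar catalyst), quinoline, EtOAc, rt; work-up below 30 °C
Reagents that add atoms: none
Why: Lindlar semi-hydrogenation should stop at the alkene for both terminal alkynes while the ketone, the benzylic C2–O1 bond and the MOM ethers stay untouched, and cold handling prevents a premature sigmatropic shift.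

Step 8
Reactants: 10 racemic bis(1,1-dimethylallyl ether) flavanone
Product: 11 (2S)-7-(methoxymethoxy)-2-[2-(methoxymethoxy)-4-(2-methylbut-3-en-2-yloxy)phenyl]-5-(2-methylbut-3-en-2-yloxy)chroman-4-one
Conditions: Cp*RhCl[(R,R)-TsDPEN] (1 mol%), HCO2H/Et3N (5:2), EtOAc, rt, stopped just past half conversion
Reagents that add atoms: none
Why: This is a kinetic resolution by Noyori-type asymmetric transfer hydrogenation, a known process for racemic flavanones: the (R,R)-catalyst makes 4R carbinols, which agrees with the intrinsic preference for the 2,4-cis alcohol only in the (2R)-enantiomer, so that enantiomer is reduced to the (2R,4R)-flavan-4-ol while the (2S)-ketone is left and separated by chromatography, with vinyl groups and MOM ethers inert.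

Step 9
Reactants: 11 (2S)-bis(1,1-dimethylallyl ether) flavanone
Product: 13 (2S)-5-hydroxy-2-[4-hydroxy-2-(methoxymethoxy)-5-(3-methylbut-2-en-1-yl)phenyl]-7-(methoxymethoxy)-6-(3-methylbut-2-en-1-yl)chroman-4-one, via ring-A mono-rearranged ether 12 (not isolated)
Conditions: toluene (degassed, 0.02 M), 120 °C, sealed tube, silanised glass
Reagents that add atoms: none
Why: Each aryl 1,1-dimethylallyl ether undergoes a concerted suprafacial [3,3]-sigmatropic shift through a chair-like six-membered transition state, in which the vinyl CH2 terminus bonds to the ortho carbon as the tertiary C–O bond breaks, and the cyclohexadienone so formed enolises to the phenol; this is the aromatic ortho-Claisen rearrangement, long established for making ortho-prenylphenols in the flavonoid and coumarin series. The gem-dimethyl group weakens the breaking bond, so that about 120 °C without additive should suffice, and the allyl inversion turns the tertiary ether into the linear prenyl chain. On ring A the shift can end only at C6, because the other neighbour of C5 is the substituted fusion carbon C4a, so an 8-prenyl isomer is excluded by structure; the new 5-OH is held by a hydrogen bond to the C4 carbonyl, and this shift on the more electron-rich ring should come first and give 12. On ring B the step needs C5' over C3', which is a preference and not an exclusion: C5' is para to the donor O2', the position that a meta-alkoxy group favours, whereas C3' lies between two oxygens and is screened by the OCH2OMe group on O2', which the large C1' substituent turns towards C3'. No ring is closed and no stereocentre is made. C2 is a spectator that must not be lost, which is why a dilute, aprotic medium free of acid and base is used, so that neither retro-oxa-Michael opening of ring C nor expulsion of O1 through a quinone methide of the freed 4'-phenol is promoted.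

Step 10
Reactants: 13 (2S)-diprenylated bis(MOM) flavanone
Product: 14 (2S)-2-[2,4-dihydroxy-5-(3-methylbut-2-en-1-yl)phenyl]-5,7-dihydroxy-6-(3-methylbut-2-en-1-yl)chroman-4-one
Conditions: HCl (ca. 1 M), MeOH, 40–45 °C, stopped at full conversion
Reagents that add atoms: none
Why: Acid-catalysed transacetalisation of the two phenolic MOM ethers to dimethoxymethane is standard for prenylated flavanones; dilute acid and gentle warming are chosen because opening of ring C (loss of C2 configuration, drift of the prenyl group from C6 to C8) is mainly base-driven and chroman formation from ortho-prenylphenols needs stronger acid.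

Compound list
1 | 2,4-dihydroxybenzaldehyde | O=Cc1ccc(O)cc1O | starting material
2 | 3-chloro-3-methylbut-1-yne | CC(C)(Cl)C#C | starting material
3 | 2-hydroxy-4-(2-methylbut-3-yn-2-yloxy)benzaldehyde | O=Cc1ccc(OC(C)(C)C#C)cc1O | intermediate
4 | 2-(methoxymethoxy)-4-(2-methylbut-3-yn-2-yloxy)benzaldehyde | O=Cc1ccc(OC(C)(C)C#C)cc1OCOC | intermediate
5 | 2,4,6-trihydroxyacetophenone | CC(=O)c1c(O)cc(O)cc1O | starting material
6 | 1-[2,6-dihydroxy-4-(methoxymethoxy)phenyl]ethan-1-one | CC(=O)c1c(O)cc(OCOC)cc1O | intermediate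
7 | 1-[2-hydroxy-4-(methoxymethoxy)-6-(2-methylbut-3-yn-2-yloxy)phenyl]ethan-1-one | CC(=O)c1c(O)cc(OCOC)cc1OC(C)(C)C#C | intermediate
8 | (E)-1-[2-hydroxy-4-(methoxymethoxy)-6-(2-methylbut-3-yn-2-yloxy)phenyl]-3-[2-(methoxymethoxy)-4-(2-methylbut-3-yn-2-yloxy)phenyl]prop-2-en-1-one | O=C(/C=C/c1ccc(OC(C)(C)C#C)cc1OCOC)c1c(O)cc(OCOC)cc1OC(C)(C)C#C | intermediate
9 | rac-7-(methoxymethoxy)-2-[2-(methoxymethoxy)-4-(2-methylbut-3-yn-2-yloxy)phenyl]-5-(2-methylbut-3-yn-2-yloxy)chroman-4-one | C#CC(C)(C)Oc1ccc(C2CC(=O)c3c(OC(C)(C)C#C)cc(OCOC)cc3O2)c(OCOC)c1 | intermediate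
10 | rac-7-(methoxymethoxy)-2-[2-(methoxymethoxy)-4-(2-methylbut-3-en-2-yloxy)phenyl]-5-(2-methylbut-3-en-2-yloxy)chroman-4-one | C=CC(C)(C)Oc1ccc(C2CC(=O)c3c(OC(C)(C)C=C)cc(OCOC)cc3O2)c(OCOC)c1 | intermediate
11 | (2S)-7-(methoxymethoxy)-2-[2-(methoxymethoxy)-4-(2-methylbut-3-en-2-yloxy)phenyl]-5-(2-methylbut-3-en-2-yloxy)chroman-4-one | C=CC(C)(C)Oc1ccc([C@@H]2CC(=O)c3c(OC(C)(C)C=C)cc(OCOC)cc3O2)c(OCOC)c1 | intermediate
12 | (2S)-5-hydroxy-7-(methoxymethoxy)-2-[2-(methoxymethoxy)-4-(2-methylbut-3-en-2-yloxy)phenyl]-6-(3-methylbut-2-en-1-yl)chroman-4-one | C=CC(C)(C)Oc1ccc([C@@H]2CC(=O)c3c(O)c(CC=C(C)C)c(OCOC)cc3O2)c(OCOC)c1 | intermediate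
13 | (2S)-5-hydroxy-2-[4-hydroxy-2-(methoxymethoxy)-5-(3-methylbut-2-en-1-yl)phenyl]-7-(methoxymethoxy)-6-(3-methylbut-2-en-1-yl)chroman-4-one | COCOc1cc(O)c(CC=C(C)C)cc1[C@@H]1CC(=O)c2c(O)c(CC=C(C)C)c(OCOC)cc2O1 | intermediate
14 | (2S)-2-[2,4-dihydroxy-5-(3-methylbut-2-en-1-yl)phenyl]-5,7-dihydroxy-6-(3-methylbut-2-en-1-yl)chroman-4-one | CC(C)=CCc1cc([C@@H]2CC(=O)c3c(cc(O)c(CC=C(C)C)c3O)O2)c(O)cc1O | target

Total step count: 10. Longest linear sequence: 8 steps (steps 3 to 10, from 5).

Steps most likely to fail

Step 9. Part of the ring-B shift may run to C3' instead of C5'. The configuration at C2 may erode by reversible opening of ring C once the 4'-phenol is free. A tertiary allyl group may also be lost by ionisation.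

The fallback sets out from 4, uses 7, and returns at 14. It separates the two shifts, so that ring B is prenylated before any stereocentre exists.
- Aldehyde 4 is semi-hydrogenated as in step 7 to 2-(methoxymethoxy)-4-(2-methylbut-3-en-2-yloxy)benzaldehyde F1.
- Heating F1 in toluene gives 4-hydroxy-2-(methoxymethoxy)-5-(3-methylbut-2-en-1-yl)benzaldehyde F2, and regioisomeric material is removed at this small-molecule stage.
- MOMCl and i-Pr2NEt then give 2,4-bis(methoxymethoxy)-5-(3-methylbut-2-en-1-yl)benzaldehyde F3.
- Claisen–Schmidt condensation of F3 with 7 gives the ring-B-prenylated chalcone F4.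
- NaOAc in EtOH closes F4 to the racemic 5-O-propargyl flavanone F5.
- Lindlar semi-hydrogenation of F5 gives the racemic 5-O-(1,1-dimethylallyl) flavanone F6.
- The resolution of step 8 leaves the (2S)-5-O-(1,1-dimethylallyl) flavanone F7 beside the (2R,4R)-flavan-4-ol F8.
- A single Claisen shift on ring A, now in a substrate without a free ring-B phenol, gives the (2S)-tris(MOM) diprenylflavanone F9.
- Methanolic HCl as in step 10 converts F9 into 14.

Step 8. Hydride transfer may be slow, or may discriminate poorly between the enantiomers, because the carbonyl group is crowded by the tertiary ether on O5.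

The fallback sets out from 10 and returns at 11. It replaces the chemical resolution by a physical one. Racemic 10 is separated by preparative supercritical-fluid chromatography on a polysaccharide-based chiral stationary phase at or below 30 °C. This gives 11 and the (2R)-bis(1,1-dimethylallyl ether) flavanone F10, which is set aside.

Step 4. O-alkylation of the hindered, partly chelated phenol may be sluggish. Alkylation at carbon of the electron-rich ring or a second etherification may compete.

The fallback sets out from 6 and returns at 10. It makes the tertiary allyl ether directly by palladium-catalysed allylic etherification (Tsuji–Trost type), without an alkyne on ring A.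
- 2-Methylbut-3-en-2-ol is converted with n-BuLi and Boc2O into tert-butyl 2-methylbut-3-en-2-yl carbonate F11.
- With Pd(PPh3)4 in THF at 0 °C, phenol 6 attacks the more substituted end of the 1,1-dimethylallyl palladium complex under kinetic control. This gives 1-[2-hydroxy-4-(methoxymethoxy)-6-(2-methylbut-3-en-2-yloxy)phenyl]ethan-1-one F12.
- Condensation of F12 with 4 as in step 5 gives the mixed allyl/propargyl chalcone F13.
- Ring closure with NaOAc in EtOH at no more than 50 °C gives the racemic mixed allyl/propargyl flavanone F14.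
- The semi-hydrogenation of step 7, now of a single alkyne, leads to 10.

Further compounds
F1 | step 9 | 2-(methoxymethoxy)-4-(2-methylbut-3-en-2-yloxy)benzaldehyde | O=Cc1ccc(OC(C)(C)C=C)cc1OCOC
F2 | step 9 | 4-hydroxy-2-(methoxymethoxy)-5-(3-methylbut-2-en-1-yl)benzaldehyde | O=Cc1cc(CC=C(C)C)c(O)cc1OCOC
F3 | step 9 | 2,4-bis(methoxymethoxy)-5-(3-methylbut-2-en-1-yl)benzaldehyde | O=Cc1cc(CC=C(C)C)c(OCOC)cc1OCOC
F4 | step 9 | (E)-3-[2,4-bis(methoxymethoxy)-5-(3-methylbut-2-en-1-yl)phenyl]-1-[2-hydroxy-4-(methoxymethoxy)-6-(2-methylbut-3-yn-2-yloxy)phenyl]prop-2-en-1-one | O=C(/C=C/c1cc(CC=C(C)C)c(OCOC)cc1OCOC)c1c(O)cc(OCOC)cc1OC(C)(C)C#C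
F5 | step 9 | rac-2-[2,4-bis(methoxymethoxy)-5-(3-methylbut-2-en-1-yl)phenyl]-7-(methoxymethoxy)-5-(2-methylbut-3-yn-2-yloxy)chroman-4-one | COCOc1cc(OCOC)c(CC=C(C)C)cc1C1CC(=O)c2c(OC(C)(C)C#C)cc(OCOC)cc2O1
F6 | step 9 | rac-2-[2,4-bis(methoxymethoxy)-5-(3-methylbut-2-en-1-yl)phenyl]-7-(methoxymethoxy)-5-(2-methylbut-3-en-2-yloxy)chroman-4-one | COCOc1cc(OCOC)c(CC=C(C)C)cc1C1CC(=O)c2c(OC(C)(C)C=C)cc(OCOC)cc2O1
F7 | step 9 | (2S)-2-[2,4-bis(methoxymethoxy)-5-(3-methylbut-2-en-1-yl)phenyl]-7-(methoxymethoxy)-5-(2-methylbut-3-en-2-yloxy)chroman-4-one | COCOc1cc(OCOC)c(CC=C(C)C)cc1[C@@H]1CC(=O)c2c(OC(C)(C)C=C)cc(OCOC)cc2O1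
F8 | step 9 | (2R,4R)-2-[2,4-bis(methoxymethoxy)-5-(3-methylbut-2-en-1-yl)phenyl]-7-(methoxymethoxy)-5-(2-methylbut-3-en-2-yloxy)chroman-4-ol | COCOc1cc(OCOC)c(CC=C(C)C)cc1[C@H]1C[C@@H](O)c2c(OC(C)(C)C=C)cc(OCOC)cc2O1
F9 | step 9 | (2S)-2-[2,4-bis(methoxymethoxy)-5-(3-methylbut-2-en-1-yl)phenyl]-5-hydroxy-7-(methoxymethoxy)-6-(3-methylbut-2-en-1-yl)chroman-4-one | COCOc1cc(OCOC)c(CC=C(C)C)cc1[C@@H]1CC(=O)c2c(O)c(CC=C(C)C)c(OCOC)cc2O1
F10 | step 8 | (2R)-7-(methoxymethoxy)-2-[2-(methoxymethoxy)-4-(2-methylbut-3-en-2-yloxy)phenyl]-5-(2-methylbut-3-en-2-yloxy)chroman-4-one | C=CC(C)(C)Oc1ccc([C@H]2CC(=O)c3c(OC(C)(C)C=C)cc(OCOC)cc3O2)c(OCOC)c1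
F11 | step 4 | tert-butyl 2-methylbut-3-en-2-yl carbonate | C=CC(C)(C)OC(=O)OC(C)(C)C
F12 | step 4 | 1-[2-hydroxy-4-(methoxymethoxy)-6-(2-methylbut-3-en-2-yloxy)phenyl]ethan-1-one | CC(=O)c1c(O)cc(OCOC)cc1OC(C)(C)C=C
F13 | step 4 | (E)-1-[2-hydroxy-4-(methoxymethoxy)-6-(2-methylbut-3-en-2-yloxy)phenyl]-3-[2-(methoxymethoxy)-4-(2-methylbut-3-yn-2-yloxy)phenyl]prop-2-en-1-one | O=C(/C=C/c1ccc(OC(C)(C)C#C)cc1OCOC)c1c(O)cc(OCOC)cc1OC(C)(C)C=C
F14 | step 4 | rac-7-(methoxymethoxy)-2-[2-(methoxymethoxy)-4-(2-methylbut-3-yn-2-yloxy)phenyl]-5-(2-methylbut-3-en-2-yloxy)chroman-4-one | C#CC(C)(C)Oc1ccc(C2CC(=O)c3c(OC(C)(C)C=C)cc(OCOC)cc3O2)c(OCOC)c1
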